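**Strategy.** The cyclohexane (target numbering: C1 = CBr, C2 and C4 = CHCl, C5 = quaternary carbon) is cut at C3–C4 and C5–C6. A catalytic enantioselective Diels–Alder reaction between 2-(triisopropylsilyloxy)butadiene and (Z)-3-chloro-2-methylacrolein closes the ring and sets C4 and C5 together. The C4 chlorine is cis to the formyl group (later the chlorovinyl group) because of the alkene geometry, and the catalyst fixes the quaternary centre. The step exploits the cis C4–Cl/C5–vinyl relation and the 1,4-relation of C2 and C5, which puts the enol ether oxygen on C2. That enol ether then steers chloroformylation, reductive transposition and halohydrin chemistry at C1 and C2.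

Key step: step 4

Remark on numbering: ring atoms are named as in the target throughout: C1 (CBr), C2 (CHCl), C3 (CH2), C4 (CHCl), C5 (quaternary C), C6 (CH2).

Assumption: with the (S)-oxazaborolidinium catalyst the diene is taken to add to the same α-face of the bound enal as in the known reactions of 2-methylacrolein (the Si face at C2 of 4); if the sense proves opposite, the (R)-catalyst is used and nothing else changes.

Step 1
Reactants: 1 prop-2-yn-1-ol
Product: 3 (Z)-3-chloro-2-methylprop-2-en-1-ol, via chelated alkenylmagnesium alkoxide 2 (not isolated)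
Conditions: MeMgBr (2.5 equiv), CuI (10 mol %), Et2O, −10 °C → rt; then NCS, THF, −30 °C → rt; aq. NH4Cl
Reagents that add atoms: methylmagnesium bromide (C[Mg]Br); N-chlorosuccinimide (O=C1CCC(=O)N1Cl)
Why: Copper-catalysed anti-carbomagnesiation of the propargylic alkoxide (Duboudin reaction) puts the methyl group on C2 and magnesium on C3 cis to the CH2O group through chelate 2, and electrophilic chlorination of the alkenyl–Mg bond proceeds with retention, so the Z geometry (Cl cis to CH2OH) is fixed here.

Step 2
Reactants: 3 (Z)-3-chloro-2-methylprop-2-en-1-ol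
Product: 4 (Z)-3-chloro-2-methylprop-2-enal
Conditions: activated MnO2, CH2Cl2, rt; used as a solution
Reagents that add atoms: none
Why: MnO2 oxidation of an allylic alcohol is neutral and heterogeneous, so the Z-chloroalkene geometry should be carried into the enal unchanged.

Step 3
Reactants: 5 but-3-en-2-one
Product: 6 2-(triisopropylsilyloxy)buta-1,3-diene
Conditions: TIPSOTf, Et3N, Et2O, 0 °C → rt
Reagents that add atoms: triisopropylsilyl triflate (CC(C)[Si](C(C)C)(C(C)C)OS(=O)(=O)C(F)(F)F)
Why: Soft enolisation and O-silylation of the enone (silyl triflate/amine) gives the cross-conjugated 2-silyloxydiene; no stereocentre is formed.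

Step 4
Reactants: 4 (Z)-3-chloro-2-methylprop-2-enal; 6 2-(triisopropylsilyloxy)buta-1,3-diene
Product: 7 (1S,6S)-6-chloro-1-methyl-4-(triisopropylsilyloxy)cyclohex-3-ene-1-carbaldehyde
Conditions: (S)-3,3-diphenyl-1-(o-tolyl)tetrahydropyrrolo[1,2-c][1,3,2]oxazaborole (20 mol %), Tf2NH (18 mol %), CH2Cl2, −78 → −40 °C
Reagents that add atoms: none
Why: The oxazaborolidinium ion binds the formyl oxygen of 4 and the diene adds in a concerted but asynchronous [4+2] cycloaddition in which the bond from the diene CH2 next to the silyloxy carbon to the β-carbon (CHCl) runs ahead of the bond to the α-carbon; the closest known reaction type is the oxazaborolidinium-catalysed enantioselective Diels–Alder reaction of 2-substituted acroleins with 2-silyloxybutadienes. The six-membered ring is closed by intermolecular [4+2] cycloaddition, suprafacial on both components, which forms C3–C4 and C5–C6 of the target. The C4 stereocentre (Cl cis to the formyl group on C5) follows from stereospecific suprafacial addition to the Z alkene, and the absolute configuration of the quaternary C5 follows from the catalyst, which shields one face of the s-trans enal so that the diene adds to the Si face of the α-carbon. The step needs "para" regioselectivity, secured by the 2-silyloxy group, whose adjacent terminus has the larger HOMO coefficient and bonds to the β-carbon, so that the enol ether carbon ends 1,4 to the quaternary carbon. It also needs cycloaddition to outrun Mukaiyama–Michael addition with chloride loss and Z/E isomerisation of the β-chloroenal, which the low temperature, the non-nucleophilic triflimide counter-ion and the absence of free chloride should secure. No endo/exo issue arises because both diene termini are unsubstituted.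

Step 5
Reactants: 7 (1S,6S)-6-chloro-1-methyl-4-(triisopropylsilyloxy)cyclohex-3-ene-1-carbaldehyde
Product: 8 triisopropyl{[(4S,5S)-5-chloro-4-[(E)-2-chloroethenyl]-4-methylcyclohex-1-en-1-yl]oxy}silane
Conditions: CrCl2 (6 equiv), CHCl3 (2 equiv), THF, 65 °C
Reagents that add atoms: chloroform (ClC(Cl)Cl)
Why: Takai–Utimoto chloro-olefination: the gem-dichromium reagent from CHCl3 and CrCl2 adds to the aldehyde and anti-elimination gives the (E)-chloroalkene, while the silyl enol ether and the unactivated secondary chloride should be inert to Cr(II).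

Step 6
Reactants: 8 triisopropyl{[(4S,5S)-5-chloro-4-[(E)-2-chloroethenyl]-4-methylcyclohex-1-en-1-yl]oxy}silane
Product: 11 (4S,5S)-2,4-dichloro-5-[(E)-2-chloroethenyl]-5-methylcyclohex-1-ene-1-carbaldehyde, via enaminone 9 (not isolated), via chlorovinyl iminium chloride 10 (not isolated)
Conditions: POCl3 (3 equiv), DMF (5 equiv), CH2Cl2, 0 → 45 °C; then aq. NaOAc
Reagents that add atoms: N,N-dimethylformamide (CN(C)C=O); phosphoryl chloride (O=P(Cl)(Cl)Cl); water (O)
Why: Vilsmeier–Haack–Arnold chloroformylation: the enol ether attacks the chloroiminium ion at its nucleophilic carbon (the future C1), so the regiochemistry set by the cycloaddition is kept, and a second equivalent converts the vinylogous amide 9 into iminium salt 10, whose hydrolysis gives the β-chloroenal with chlorine on the future C2; no stereocentre is touched.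

Step 7
Reactants: 11 (4S,5S)-2,4-dichloro-5-[(E)-2-chloroethenyl]-5-methylcyclohex-1-ene-1-carbaldehyde
Product: 12 [(4S,5S)-2,4-dichloro-5-[(E)-2-chloroethenyl]-5-methylcyclohex-1-en-1-yl]methanol
Conditions: NaBH4, CeCl3·7H2O, MeOH, −20 → 0 °C
Reagents that add atoms: none
Why: Luche 1,2-reduction of the enal to the primary allylic alcohol; vinylic and secondary chlorides are not reduced by borohydride under these conditions.

Step 8
Reactants: 12 [(4S,5S)-2,4-dichloro-5-[(E)-2-chloroethenyl]-5-methylcyclohex-1-en-1-yl]methanol
Product: 15 (1S,2S,5R)-1,5-dichloro-2-[(E)-2-chloroethenyl]-2-methyl-4-methylidenecyclohexane, via sulfonylhydrazine 13 (not isolated), via allylic diazene 14 (not isolated)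
Conditions: 2-nitrobenzenesulfonylhydrazide (NBSH), PPh3, DEAD, THF, −30 → 23 °C
Reagents that add atoms: none
Why: Myers reductive 1,3-transposition: Mitsunobu N-alkylation of NBSH gives 13, loss of arenesulfinic acid gives diazene 14, and its retro-ene loss of N2 delivers hydrogen to the chlorine-bearing carbon (C2) and moves the alkene to the exocyclic position, the hydrogen arriving axially on the half-chair that keeps the C4 chlorine pseudo-equatorial (syn to the axial C4–H, not to an axial C4–Cl), so that the C2 chlorine should end equatorial and cis to the C4 chlorine.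

Step 9
Reactants: 15 (1S,2S,5R)-1,5-dichloro-2-[(E)-2-chloroethenyl]-2-methyl-4-methylidenecyclohexane
Product: 16 (1R,2R,4S,5S)-2,4-dichloro-1-(chloromethyl)-5-[(E)-2-chloroethenyl]-5-methylcyclohexan-1-ol
Conditions: trichloroisocyanuric acid (0.4 equiv), acetone/H2O 4:1, 0 °C
Reagents that add atoms: trichloroisocyanuric acid (O=C1N(Cl)C(=O)N(Cl)C(=O)N1Cl); water (O)
Why: Chlorohydrin formation by anti addition of Cl+ and water with Markovnikov regiochemistry (as for methallyl chloride): the chloronium ion should form on the equatorial face of the 1,1-disubstituted alkene, away from the axial chlorovinyl group on C5, and water then opens it at the tertiary carbon from the axial side, which puts OH cis to the chlorovinyl group and CH2Cl equatorial, while the electron-poor chlorovinyl alkene should not react.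

Step 10
Reactants: 16 (1R,2R,4S,5S)-2,4-dichloro-1-(chloromethyl)-5-[(E)-2-chloroethenyl]-5-methylcyclohexan-1-ol
Product: 17 (1R,2R,4S,5S)-1-bromo-2,4-dichloro-1-(chloromethyl)-5-[(E)-2-chloroethenyl]-5-methylcyclohexane
Conditions: HBr (33 % in AcOH), LiBr, CH2Cl2, 0 °C → rt
Reagents that add atoms: hydrogen bromide (Br)
Why: Conversion of a β-chloro tertiary alcohol into the vicinal bromochloride by acid-promoted substitution with neighbouring-group participation: the antiperiplanar chlorine of the CH2Cl group assists loss of water to a chloriranium ion on the equatorial face and bromide opens it at the tertiary carbon from the axial side, so that C1 is substituted with net retention (double inversion) and bromine ends cis to the C2 chlorine and to the chlorovinyl group.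

**Compound list**

1 | prop-2-yn-1-ol | C#CCO | starting material
2 | bromomagnesium (Z)-3-(bromomagnesio)-2-methylprop-2-en-1-olate (chelate) | Br[Mg]OC/C(C)=C\[Mg]Br | intermediate
3 | (Z)-3-chloro-2-methylprop-2-en-1-ol | OC/C(C)=C\Cl | intermediate
4 | (Z)-3-chloro-2-methylprop-2-enal | O=C/C(C)=C\Cl | intermediate
5 | but-3-en-2-one (methyl vinyl ketone) | CC(=O)C=C | starting material
6 | 2-(triisopropylsilyloxy)buta-1,3-diene | C=CC(=C)O[Si](C(C)C)(C(C)C)C(C)C | intermediate
7 | (1S,6S)-6-chloro-1-methyl-4-(triisopropylsilyloxy)cyclohex-3-ene-1-carbaldehyde | C[C@@]1(C=O)CC=C(O[Si](C(C)C)(C(C)C)C(C)C)C[C@@H]1Cl | intermediate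
8 | triisopropyl{[(4S,5S)-5-chloro-4-[(E)-2-chloroethenyl]-4-methylcyclohex-1-en-1-yl]oxy}silane | C[C@@]1(/C=C/Cl)CC=C(O[Si](C(C)C)(C(C)C)C(C)C)C[C@@H]1Cl | intermediate
9 | (2E,4S,5S)-5-chloro-4-[(E)-2-chloroethenyl]-2-[(dimethylamino)methylidene]-4-methylcyclohexan-1-one | C[C@@]1(/C=C/Cl)C/C(=C\N(C)C)C(=O)C[C@@H]1Cl | intermediate
10 | N-{[(4S,5S)-2,4-dichloro-5-[(E)-2-chloroethenyl]-5-methylcyclohex-1-en-1-yl]methylidene}-N-methylmethanaminium chloride | C[C@@]1(/C=C/Cl)CC(C=[N+](C)C)=C(Cl)C[C@@H]1Cl.[Cl-] | intermediate
11 | (4S,5S)-2,4-dichloro-5-[(E)-2-chloroethenyl]-5-methylcyclohex-1-ene-1-carbaldehyde | C[C@@]1(/C=C/Cl)CC(C=O)=C(Cl)C[C@@H]1Cl | intermediate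
12 | [(4S,5S)-2,4-dichloro-5-[(E)-2-chloroethenyl]-5-methylcyclohex-1-en-1-yl]methanol | C[C@@]1(/C=C/Cl)CC(CO)=C(Cl)C[C@@H]1Cl | intermediate
13 | N-{[(4S,5S)-2,4-dichloro-5-[(E)-2-chloroethenyl]-5-methylcyclohex-1-en-1-yl]methyl}-2-nitrobenzenesulfonohydrazide | C[C@@]1(/C=C/Cl)CC(CN(N)S(=O)(=O)c2ccccc2[N+](=O)[O-])=C(Cl)C[C@@H]1Cl | intermediate
14 | {[(4S,5S)-2,4-dichloro-5-[(E)-2-chloroethenyl]-5-methylcyclohex-1-en-1-yl]methyl}diazene | C[C@@]1(/C=C/Cl)CC(CN=N)=C(Cl)C[C@@H]1Cl | intermediate
15 | (1S,2S,5R)-1,5-dichloro-2-[(E)-2-chloroethenyl]-2-methyl-4-methylidenecyclohexane | C[C@@]1(/C=C/Cl)CC(=C)[C@H](Cl)C[C@@H]1Cl | intermediate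
16 | (1R,2R,4S,5S)-2,4-dichloro-1-(chloromethyl)-5-[(E)-2-chloroethenyl]-5-methylcyclohexan-1-ol | C[C@@]1(/C=C/Cl)C[C@@](O)(CCl)[C@H](Cl)C[C@@H]1Cl | intermediate
17 | (1R,2R,4S,5S)-1-bromo-2,4-dichloro-1-(chloromethyl)-5-[(E)-2-chloroethenyl]-5-methylcyclohexane | C[C@@]1(/C=C/Cl)C[C@@](Br)(CCl)[C@H](Cl)C[C@@H]1Cl | target

**Totals.** Total step count: 10. Longest linear sequence: 9 steps (1, 2, 4–10); step 3 is a one-step branch.

**Steps most likely to fail**

Step 4. The trisubstituted β-chloroenal may react too slowly, may lose its Z geometry on the strong Lewis acid, or may undergo Mukaiyama–Michael addition with loss of chloride instead of ring closure. The fallback replaces Lewis-acid activation by a far more nucleophilic diene under hydrogen-bond catalysis. It sets out from 4, which is combined with commercial (E)-1-(dimethylamino)-3-(tert-butyldimethylsilyloxy)buta-1,3-diene and a TADDOL catalyst in toluene at −78 °C to give the amino-substituted cycloadduct (1S,2R,6S)-6-chloro-2-(dimethylamino)-1-methyl-4-(tert-butyldimethylsilyloxy)cyclohex-3-ene-1-carbaldehyde F1 (amino group next to the quaternary carbon, same para relation of enol ether and quaternary carbon). Takai chloro-olefination of the crude aldehyde should give the chlorovinyl aminocyclohexene F2. Aqueous HF in MeCN removes the silyl group and eliminates dimethylamine to give the enone (4S,5S)-5-chloro-4-[(E)-2-chloroethenyl]-4-methylcyclohex-2-en-1-one F3. Conjugate reduction with L-Selectride and trapping of the enolate with TIPSOTf comes back to the route at 8.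

Step 10. Ionisation of the tertiary alcohol is slowed by two β-chlorines, so elimination, or opening of the chloriranium ion at the primary carbon (chloride/bromide exchange), may overtake substitution at C1. The fallback forms the C–Br bond by a radical instead of a cation. It sets out from 15: ene-type allylic chlorination (NCS, cat. PhSeCl, CH2Cl2) should shift the alkene into the ring and give the allylic chloride (3S,4S,6R)-4,6-dichloro-1-(chloromethyl)-3-[(E)-2-chloroethenyl]-3-methylcyclohex-1-ene F4. Markovnikov hydrobromination by metal-hydride hydrogen-atom transfer (Co(acac)2, t-BuOOH, Et3SiH, TsBr) then adds hydrogen to C6 and bromine to the tertiary radical at C1, with the CH2Cl group expected to settle equatorial, and comes back at 17.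

Step 8. Sigmatropic hydrogen delivery to the fully substituted, chlorine-bearing alkene carbon may be slower than decomposition of the diazene, or may take place on both faces. The fallback sets C2 by reagent-controlled reduction and SN2 chlorination instead of transposition. It sets out from 8: Eschenmoser's salt gives the Mannich base (4S,5S)-5-chloro-4-[(E)-2-chloroethenyl]-2-[(dimethylamino)methyl]-4-methylcyclohexan-1-one F5. N-methylation with MeI gives the trimethylammonium iodide F6, which eliminates with DBU to the exo-methylene ketone (4S,5S)-5-chloro-4-[(E)-2-chloroethenyl]-4-methyl-2-methylidenecyclohexan-1-one F7. CBS reduction ((R)-Me-CBS, catecholborane, alkenyl carbon as the large group) should give the allylic alcohol (1S,4S,5S)-5-chloro-4-[(E)-2-chloroethenyl]-4-methyl-2-methylidenecyclohexan-1-ol F8, with hydroxyl trans to the C4 chlorine. Magid chlorination (hexachloroacetone, PPh3), which inverts without allylic shift, comes back at 15.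

**Further compounds**

F1 | step 4 | (1S,2R,6S)-6-chloro-2-(dimethylamino)-1-methyl-4-(tert-butyldimethylsilyloxy)cyclohex-3-ene-1-carbaldehyde | C[C@@]1(C=O)[C@H](N(C)C)C=C(O[Si](C)(C)C(C)(C)C)C[C@@H]1Cl
F2 | step 4 | tert-butyl{[(3R,4R,5S)-5-chloro-4-[(E)-2-chloroethenyl]-3-(dimethylamino)-4-methylcyclohex-1-en-1-yl]oxy}dimethylsilane | C[C@@]1(/C=C/Cl)[C@H](N(C)C)C=C(O[Si](C)(C)C(C)(C)C)C[C@@H]1Cl
F3 | step 4 | (4S,5S)-5-chloro-4-[(E)-2-chloroethenyl]-4-methylcyclohex-2-en-1-one | C[C@@]1(/C=C/Cl)C=CC(=O)C[C@@H]1Cl
F4 | step 10 | (3S,4S,6R)-4,6-dichloro-1-(chloromethyl)-3-[(E)-2-chloroethenyl]-3-methylcyclohex-1-ene | C[C@@]1(/C=C/Cl)C=C(CCl)[C@H](Cl)C[C@@H]1Cl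
F5 | step 8 | (4S,5S)-5-chloro-4-[(E)-2-chloroethenyl]-2-[(dimethylamino)methyl]-4-methylcyclohexan-1-one (both C2 epimers) | C[C@@]1(/C=C/Cl)CC(CN(C)C)C(=O)C[C@@H]1Cl
F6 | step 8 | 1-[(4S,5S)-4-chloro-5-[(E)-2-chloroethenyl]-5-methyl-2-oxocyclohexyl]-N,N,N-trimethylmethanaminium iodide | C[C@@]1(/C=C/Cl)CC(C[N+](C)(C)C)C(=O)C[C@@H]1Cl.[I-]
F7 | step 8 | (4S,5S)-5-chloro-4-[(E)-2-chloroethenyl]-4-methyl-2-methylidenecyclohexan-1-one | C[C@@]1(/C=C/Cl)CC(=C)C(=O)C[C@@H]1Cl
F8 | step 8 | (1S,4S,5S)-5-chloro-4-[(E)-2-chloroethenyl]-4-methyl-2-methylidenecyclohexan-1-ol | C[C@@]1(/C=C/Cl)CC(=C)[C@@H](O)C[C@@H]1Cl
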